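**Plan**

- Flavan numbering is used: ring A is the benzo ring (C4a, C5–C8, C8a), ring C the dihydropyran (O1, C2, C3, C4), ring B the pendant aryl group and ring D the dimethylpyran fused to ring B.
- Retrosynthesis: the 6-(1,1-dimethylallyl)/7-OH pair is first traced back to a 7-O-prenyl ether (aromatic Claisen rearrangement). Ring C is then cut at C3–C4 and at O1–C8a, which gives a ring A benzyl halide and a ring B aryl oxirane.
- Enabling feature: C4 is a benzylic carbon of ring A and C8a is the ring carbon next to it, while O1 already sits on the stereocentre C2 and C3 is an unsubstituted CH2. An ortho-bromobenzyl metal (C4 nucleophile, C8a–Br electrophile) can therefore meet an aryl oxirane (C3 electrophile, O1 nucleophile once opened) in a [3+3] annulation that never touches the C2–O1 bond.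
- Forward order: ring D is built on ring B by propargyl ether rearrangement, the prenyl group is coupled in and the aldehyde becomes the oxirane. Ring A arrives as a Grignard reagent and ring C closes in the same flask. Claisen rearrangement and desilylation finish the route.
- Stereochemistry: C2 is the only stereocentre. It is set by hydrolytic kinetic resolution of the oxirane (R) and carried unchanged into the (S)-flavan.

Key step: step 11

Remark: the (R,R) cobalt–salen catalyst is assumed to leave the (R)-oxirane unreacted, as it does for styrene oxide.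

**Route**

Step 1
Reactants: 1 2-bromo-4,5-dimethoxybenzaldehyde
Product: 2 2-bromo-4,5-dihydroxybenzaldehyde
Conditions: BBr3, CH2Cl2, −78 °C to rt; aqueous work-up
Reagents that add atoms: none
Why: Lewis acid demethylation with BBr3 should cleave both aryl methyl ethers and leave the aldehyde and the aryl bromide untouched.

Step 2
Reactants: 2 2-bromo-4,5-dihydroxybenzaldehyde
Product: 3 2-bromo-5-hydroxy-4-[(2-methylbut-3-yn-2-yl)oxy]benzaldehyde
Conditions: 3-chloro-3-methylbut-1-yne (1.1 equiv), DBU (1.05 equiv), CuCl2 (1 mol %), MeCN, 0 °C, argon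
Reagents that add atoms: 3-chloro-3-methylbut-1-yne, C#CC(C)(C)Cl
Why: The 4-OH para to the formyl group is the more acidic phenol, so one equivalent of DBU should give mainly the 4-phenoxide, which is alkylated in a copper-catalysed O-propargylation with the tertiary propargylic chloride.

Step 3
Reactants: 3 2-bromo-5-hydroxy-4-[(2-methylbut-3-yn-2-yl)oxy]benzaldehyde
Product: 4 2-bromo-4-[(2-methylbut-3-yn-2-yl)oxy]-5-[(triisopropylsilyl)oxy]benzaldehyde
Conditions: i-Pr3SiCl, imidazole, DMF, rt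
Reagents that add atoms: triisopropylsilyl chloride, CC(C)[Si](Cl)(C(C)C)C(C)C
Why: Standard phenol silylation; the triisopropylsilyl ether is chosen because it should survive the later heating, the Grignard reagent and the carbonate base, and it comes off with fluoride at the end.

Step 4
Reactants: 4 2-bromo-4-[(2-methylbut-3-yn-2-yl)oxy]-5-[(triisopropylsilyl)oxy]benzaldehyde
Product: 5 5-bromo-2,2-dimethyl-8-[(triisopropylsilyl)oxy]-2H-chromene-6-carbaldehyde
Conditions: N,N-diethylaniline, 180 °C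
Reagents that add atoms: none
Why: Aryl propargyl ether Claisen rearrangement to the only free position ortho to the ether oxygen, then enolisation, 1,5-hydrogen shift and oxa-6π electrocyclisation, should close ring D as the 2,2-dimethyl-2H-chromene.

Step 5
Reactants: 5 5-bromo-2,2-dimethyl-8-[(triisopropylsilyl)oxy]-2H-chromene-6-carbaldehyde
Product: 6 2,2-dimethyl-5-(3-methylbut-2-en-1-yl)-8-[(triisopropylsilyl)oxy]-2H-chromene-6-carbaldehyde
Conditions: tributyl(3-methylbut-2-en-1-yl)stannane, Pd(PPh3)4 (5 mol %), DMF, 100 °C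
Reagents that add atoms: tributyl(3-methylbut-2-en-1-yl)stannane, CCCC[Sn](CCCC)(CCCC)CC=C(C)C
Why: Stille coupling; the C–Br bond ortho to the formyl group is activated for oxidative addition and the prenylstannane should deliver the linear prenyl group without touching the chromene or the aldehyde.

Step 6
Reactants: 6 2,2-dimethyl-5-(3-methylbut-2-en-1-yl)-8-[(triisopropylsilyl)oxy]-2H-chromene-6-carbaldehyde
Product: 7 rac-2-[2,2-dimethyl-5-(3-methylbut-2-en-1-yl)-8-(triisopropylsilyloxy)-2H-chromen-6-yl]oxirane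
Conditions: Me3S+ I−, KN(SiMe3)2, THF, −20 °C; then 6, −20 °C to rt
Reagents that add atoms: trimethylsulfonium iodide, C[S+](C)C.[I-]
Why: Corey–Chaykovsky epoxidation; the sulfonium methylide adds to the aldehyde and the betaine closes to the terminal oxirane, racemic at this stage, while the aprotic amide base spares the silyl ether.

Step 7
Reactants: 7 rac-2-[2,2-dimethyl-5-(3-methylbut-2-en-1-yl)-8-(triisopropylsilyloxy)-2H-chromen-6-yl]oxirane
Product: 8 (R)-2-[2,2-dimethyl-5-(3-methylbut-2-en-1-yl)-8-(triisopropylsilyloxy)-2H-chromen-6-yl]oxirane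
Conditions: (R,R)-(salen)Co(OAc) (2 mol %, trivalent cobalt; salen = N,N'-bis(3,5-di-tert-butylsalicylidene)cyclohexane-1,2-diamine dianion), H2O (0.55 equiv), THF, 0 °C to rt; chromatography on Et3N-deactivated silica
Reagents that add atoms: none
Why: Jacobsen hydrolytic kinetic resolution; the (R,R) catalyst should hydrolyse the (S)-oxirane selectively at its terminal carbon and leave the (R)-oxirane in high enantiomeric purity, which sets the configuration of C2.

Step 8
Reactants: 9 2-bromo-4-hydroxybenzaldehyde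
Product: 10 2-bromo-4-[(3-methylbut-2-en-1-yl)oxy]benzaldehyde
Conditions: prenyl bromide, K2CO3, DMF, rt
Reagents that add atoms: 1-bromo-3-methylbut-2-ene (prenyl bromide), CC(C)=CCBr
Why: Williamson etherification of the acidic phenol; the prenyl ether later serves both as the protecting group of O7 and as the source of the 1,1-dimethylallyl group.

Step 9
Reactants: 10 2-bromo-4-[(3-methylbut-2-en-1-yl)oxy]benzaldehyde
Product: 11 {2-bromo-4-[(3-methylbut-2-en-1-yl)oxy]phenyl}methanol
Conditions: NaBH4, MeOH, 0 °C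
Reagents that add atoms: none
Why: Borohydride reduction of the aldehyde is chemoselective in the presence of the aryl bromide and the prenyl ether.

Step 10
Reactants: 11 {2-bromo-4-[(3-methylbut-2-en-1-yl)oxy]phenyl}methanol
Product: 12 2-bromo-1-(chloromethyl)-4-[(3-methylbut-2-en-1-yl)oxy]benzene
Conditions: PPh3, CCl4, MeCN, 0 °C to rt
Reagents that add atoms: carbon tetrachloride, ClC(Cl)(Cl)Cl
Why: Appel chlorination under neutral conditions should give the benzylic chloride without acid that could cleave or hydrochlorinate the prenyl ether.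

Step 11
Reactants: 12 2-bromo-1-(chloromethyl)-4-[(3-methylbut-2-en-1-yl)oxy]benzene; 8 (R)-2-[2,2-dimethyl-5-(3-methylbut-2-en-1-yl)-8-(triisopropylsilyloxy)-2H-chromen-6-yl]oxirane
Product: 15 (S)-2-[2,2-dimethyl-5-(3-methylbut-2-en-1-yl)-8-(triisopropylsilyloxy)-2H-chromen-6-yl]-7-[(3-methylbut-2-en-1-yl)oxy]chromane, via benzylmagnesium chloride 13 (not isolated), via chloromagnesium alkoxide 14 (not isolated)
Conditions: 12 (1.15 equiv), Mg turnings, Et2O, 0 °C; add to 8 and CuI (10 mol %) in THF, −40 to −10 °C; then t-BuOH (0.2 equiv, quenches excess 13), 3,4,7,8-tetramethyl-1,10-phenanthroline (20 mol %), Cs2CO3, toluene, ethers distilled off, 110 °C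
Reagents that add atoms: none
Why: Magnesium inserts into the benzylic C–Cl bond of 12 faster than into the aryl C–Br bond, and the benzylcopper species formed from 13 and CuI opens oxirane 8 by SN2 attack at the unsubstituted carbon C3, which makes the C3–C4 bond and leaves the C2–O1 bond untouched, so the R oxirane becomes the S alkoxide 14 by a change of descriptor only. The same copper charge, now ligated by the phenanthroline and with Cs2CO3 as base, then couples the alkoxide oxygen with the neighbouring C8a–Br bond in an Ullmann-type etherification (activation of the aryl bromide at monovalent copper, then C–O reductive elimination), which makes the O1–C8a bond. The closest known reaction types are the copper-catalysed Grignard opening of aryl oxiranes at the terminal carbon and the copper-catalysed cyclisation of 3-(2-bromoaryl)propan-1-ols to chromans, run here in one flask. Ring C closes in a 6-exo mode at C8a, the breaking C–Br bond lying outside the new ring. C2 is the only stereocentre and is controlled by the configuration of 8, since neither event breaks a bond at C2. The step needs opening at C3 and not at the benzylic carbon C2, which copper catalysis at low temperature and the ortho prenyl group flanking C2 should secure, and it needs cyclisation ahead of intermolecular O-arylation, which the six-membered transition state should secure.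

Step 12
Reactants: 15 (S)-2-[2,2-dimethyl-5-(3-methylbut-2-en-1-yl)-8-(triisopropylsilyloxy)-2H-chromen-6-yl]-7-[(3-methylbut-2-en-1-yl)oxy]chromane
Product: 16 (S)-2-[2,2-dimethyl-5-(3-methylbut-2-en-1-yl)-8-(triisopropylsilyloxy)-2H-chromen-6-yl]-6-(2-methylbut-3-en-2-yl)chroman-7-ol
Conditions: N,N-diethylaniline, 190 °C, sealed tube, argon, short reaction time
Reagents that add atoms: none
Why: Aromatic Claisen rearrangement of the aryl prenyl ether delivers the tertiary allyl terminus to an ortho carbon and frees the 7-OH on tautomerisation; C6 should be preferred over C8 because C8 is flanked by two oxygen substituents and C6 lies para to the donor O1, and C2 is not involved.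

Step 13
Reactants: 16 (S)-2-[2,2-dimethyl-5-(3-methylbut-2-en-1-yl)-8-(triisopropylsilyloxy)-2H-chromen-6-yl]-6-(2-methylbut-3-en-2-yl)chroman-7-ol
Product: 17 Kazinol H, (S)-6-[7-hydroxy-6-(2-methylbut-3-en-2-yl)chroman-2-yl]-2,2-dimethyl-5-(3-methylbut-2-en-1-yl)-2H-chromen-8-ol
Conditions: Bu4NF, AcOH, THF, 0 °C
Reagents that add atoms: none
Why: Fluoride cleavage of the aryl silyl ether under acetic acid buffering avoids both strong acid (ring opening at the benzylic C2–O1 bond, cyclisation of the allyl groups onto phenols) and free phenoxide.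

**Compound list**

1 | 2-bromo-4,5-dimethoxybenzaldehyde | O=Cc1cc(OC)c(OC)cc1Br | starting material
2 | 2-bromo-4,5-dihydroxybenzaldehyde | O=Cc1cc(O)c(O)cc1Br | intermediate
3 | 2-bromo-5-hydroxy-4-[(2-methylbut-3-yn-2-yl)oxy]benzaldehyde | O=Cc1cc(O)c(OC(C)(C)C#C)cc1Br | intermediate
4 | 2-bromo-4-[(2-methylbut-3-yn-2-yl)oxy]-5-[(triisopropylsilyl)oxy]benzaldehyde | O=Cc1cc(O[Si](C(C)C)(C(C)C)C(C)C)c(OC(C)(C)C#C)cc1Br | intermediate
5 | 5-bromo-2,2-dimethyl-8-[(triisopropylsilyl)oxy]-2H-chromene-6-carbaldehyde | O=Cc1cc(O[Si](C(C)C)(C(C)C)C(C)C)c2OC(C)(C)C=Cc2c1Br | intermediate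
6 | 2,2-dimethyl-5-(3-methylbut-2-en-1-yl)-8-[(triisopropylsilyl)oxy]-2H-chromene-6-carbaldehyde | O=Cc1cc(O[Si](C(C)C)(C(C)C)C(C)C)c2OC(C)(C)C=Cc2c1CC=C(C)C | intermediate
7 | rac-2-[2,2-dimethyl-5-(3-methylbut-2-en-1-yl)-8-(triisopropylsilyloxy)-2H-chromen-6-yl]oxirane | C1OC1c1cc(O[Si](C(C)C)(C(C)C)C(C)C)c2OC(C)(C)C=Cc2c1CC=C(C)C | intermediate
8 | (R)-2-[2,2-dimethyl-5-(3-methylbut-2-en-1-yl)-8-(triisopropylsilyloxy)-2H-chromen-6-yl]oxirane | C1O[C@@H]1c1cc(O[Si](C(C)C)(C(C)C)C(C)C)c2OC(C)(C)C=Cc2c1CC=C(C)C | intermediate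
9 | 2-bromo-4-hydroxybenzaldehyde | O=Cc1ccc(O)cc1Br | starting material
10 | 2-bromo-4-[(3-methylbut-2-en-1-yl)oxy]benzaldehyde | O=Cc1ccc(OCC=C(C)C)cc1Br | intermediate
11 | {2-bromo-4-[(3-methylbut-2-en-1-yl)oxy]phenyl}methanol | OCc1ccc(OCC=C(C)C)cc1Br | intermediate
12 | 2-bromo-1-(chloromethyl)-4-[(3-methylbut-2-en-1-yl)oxy]benzene | ClCc1ccc(OCC=C(C)C)cc1Br | intermediate
13 | {2-bromo-4-[(3-methylbut-2-en-1-yl)oxy]benzyl}magnesium chloride (not isolated) | Cl[Mg]Cc1ccc(OCC=C(C)C)cc1Br | intermediate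
14 | chloromagnesium (S)-3-{2-bromo-4-[(3-methylbut-2-en-1-yl)oxy]phenyl}-1-[2,2-dimethyl-5-(3-methylbut-2-en-1-yl)-8-(triisopropylsilyloxy)-2H-chromen-6-yl]propan-1-olate (not isolated) | Cl[Mg]O[C@H](c1cc(O[Si](C(C)C)(C(C)C)C(C)C)c2OC(C)(C)C=Cc2c1CC=C(C)C)CCc1ccc(OCC=C(C)C)cc1Br | intermediate
15 | (S)-2-[2,2-dimethyl-5-(3-methylbut-2-en-1-yl)-8-(triisopropylsilyloxy)-2H-chromen-6-yl]-7-[(3-methylbut-2-en-1-yl)oxy]chromane | c1cc2c(cc1OCC=C(C)C)O[C@H](c1cc(O[Si](C(C)C)(C(C)C)C(C)C)c3OC(C)(C)C=Cc3c1CC=C(C)C)CC2 | intermediate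
16 | (S)-2-[2,2-dimethyl-5-(3-methylbut-2-en-1-yl)-8-(triisopropylsilyloxy)-2H-chromen-6-yl]-6-(2-methylbut-3-en-2-yl)chroman-7-ol | C=CC(C)(C)c1cc2c(cc1O)O[C@H](c1cc(O[Si](C(C)C)(C(C)C)C(C)C)c3OC(C)(C)C=Cc3c1CC=C(C)C)CC2 | intermediate
17 | Kazinol H, (S)-6-[7-hydroxy-6-(2-methylbut-3-en-2-yl)chroman-2-yl]-2,2-dimethyl-5-(3-methylbut-2-en-1-yl)-2H-chromen-8-ol | C=CC(C)(C)c1cc2c(cc1O)O[C@H](c1cc(O)c3c(c1CC=C(C)C)C=CC(C)(C)O3)CC2 | target

**Step count and risks**

Total step count: 13. Longest linear sequence: 10 steps (steps 1–7, then 11–13, from compound 1).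

Steps most likely to fail:

Step 11. The electron-rich aryl oxirane may open at the benzylic carbon or rearrange under the Lewis acidic magnesium salts before the copper-mediated attack at C3, and the magnesium alkoxide may undergo O-arylation only sluggishly. The fallback builds the same two bonds one at a time with known chemistry, setting out from 6 and 12 and coming back at 15. Aldehyde 6 is treated with MeMgBr (THF, 0 °C) to give the racemic carbinol 1-[2,2-dimethyl-5-(3-methylbut-2-en-1-yl)-8-(triisopropylsilyloxy)-2H-chromen-6-yl]ethan-1-ol F1. Dess–Martin periodinane oxidises it to the methyl ketone 1-[2,2-dimethyl-5-(3-methylbut-2-en-1-yl)-8-(triisopropylsilyloxy)-2H-chromen-6-yl]ethan-1-one F2. The lithium enolate of F2 (LiN(SiMe3)2, THF, −78 °C) is alkylated with 12 (NaI) to give the ketone 3-{2-bromo-4-[(3-methylbut-2-en-1-yl)oxy]phenyl}-1-[2,2-dimethyl-5-(3-methylbut-2-en-1-yl)-8-(triisopropylsilyloxy)-2H-chromen-6-yl]propan-1-one F3, which carries the C3–C4 bond. Noyori transfer hydrogenation with RuCl[(S,S)-TsDPEN](p-cymene) in HCO2H/Et3N, which spares the alkenes, should give the (S)-carbinol (S)-3-{2-bromo-4-[(3-methylbut-2-en-1-yl)oxy]phenyl}-1-[2,2-dimethyl-5-(3-methylbut-2-en-1-yl)-8-(triisopropylsilyloxy)-2H-chromen-6-yl]propan-1-ol F4. Cyclisation of F4 with CuI, 3,4,7,8-tetramethyl-1,10-phenanthroline and Cs2CO3 in toluene at 110 °C gives 15.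

Step 12. The allyl group may migrate to C8 instead of C6, and at the temperature needed the ortho-(1,1-dimethylallyl)phenol may rearrange further (abnormal Claisen) or cyclise onto the phenol, all on the fully assembled molecule. The fallback moves the rearrangement to the simple ring A fragment, where the second ortho position is flanked by bromine and isomers are easy to separate; it sets out from 10 and comes back at 17. Heating 10 in N,N-diethylaniline (190 °C) should give 2-bromo-4-hydroxy-5-(2-methylbut-3-en-2-yl)benzaldehyde F5. Silylation (t-BuMe2SiOTf, 2,6-lutidine) gives 2-bromo-4-[(tert-butyldimethylsilyl)oxy]-5-(2-methylbut-3-en-2-yl)benzaldehyde F6, NaBH4 gives {2-bromo-4-[(tert-butyldimethylsilyl)oxy]-5-(2-methylbut-3-en-2-yl)phenyl}methanol F7, and PPh3/CCl4 gives [5-bromo-4-(chloromethyl)-2-(2-methylbut-3-en-2-yl)phenoxy](tert-butyl)dimethylsilane F8. Under the conditions of step 11, F8 forms {2-bromo-4-[(tert-butyldimethylsilyl)oxy]-5-(2-methylbut-3-en-2-yl)benzyl}magnesium chloride F9, which opens 8 to the chloromagnesium (S)-3-{2-bromo-4-[(tert-butyldimethylsilyl)oxy]-5-(2-methylbut-3-en-2-yl)phenyl}-1-[2,2-dimethyl-5-(3-methylbut-2-en-1-yl)-8-(triisopropylsilyloxy)-2H-chromen-6-yl]propan-1-olate F10. This cyclises to (S)-tert-butyl{[2-(2,2-dimethyl-5-(3-methylbut-2-en-1-yl)-8-(triisopropylsilyloxy)-2H-chromen-6-yl)-6-(2-methylbut-3-en-2-yl)chroman-7-yl]oxy}dimethylsilane F11. Bu4NF/AcOH removes both silyl groups and gives 17.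

Step 7. The cobalt catalyst may open the electron-rich aryl oxirane unselectively or in a Lewis acid manner, which would erode enantiomeric purity and recovery, and at best half of the material is kept. The fallback sets the stereocentre by asymmetric reduction; it sets out from 6 and comes back at 8. Chloromethyllithium (ICH2Cl, MeLi·LiBr, THF, −78 °C, cold AcOH quench) adds to 6 to give the racemic chlorohydrin 2-chloro-1-[2,2-dimethyl-5-(3-methylbut-2-en-1-yl)-8-(triisopropylsilyloxy)-2H-chromen-6-yl]ethan-1-ol F12. Dess–Martin periodinane gives the chloroketone 2-chloro-1-[2,2-dimethyl-5-(3-methylbut-2-en-1-yl)-8-(triisopropylsilyloxy)-2H-chromen-6-yl]ethan-1-one F13. Noyori transfer hydrogenation with RuCl[(S,S)-TsDPEN](p-cymene) in HCO2H/Et3N should give (R)-2-chloro-1-[2,2-dimethyl-5-(3-methylbut-2-en-1-yl)-8-(triisopropylsilyloxy)-2H-chromen-6-yl]ethan-1-ol F14. Ring closure with KOt-Bu (THF, 0 °C) gives 8 without loss of half the material.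

**Further compounds**

F1 | step 11 | rac-1-[2,2-dimethyl-5-(3-methylbut-2-en-1-yl)-8-(triisopropylsilyloxy)-2H-chromen-6-yl]ethan-1-ol | CC(O)c1cc(O[Si](C(C)C)(C(C)C)C(C)C)c2OC(C)(C)C=Cc2c1CC=C(C)C
F2 | step 11 | 1-[2,2-dimethyl-5-(3-methylbut-2-en-1-yl)-8-(triisopropylsilyloxy)-2H-chromen-6-yl]ethan-1-one | CC(=O)c1cc(O[Si](C(C)C)(C(C)C)C(C)C)c2OC(C)(C)C=Cc2c1CC=C(C)C
F3 | step 11 | 3-{2-bromo-4-[(3-methylbut-2-en-1-yl)oxy]phenyl}-1-[2,2-dimethyl-5-(3-methylbut-2-en-1-yl)-8-(triisopropylsilyloxy)-2H-chromen-6-yl]propan-1-one | O=C(CCc1ccc(OCC=C(C)C)cc1Br)c1cc(O[Si](C(C)C)(C(C)C)C(C)C)c2OC(C)(C)C=Cc2c1CC=C(C)C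
F4 | step 11 | (S)-3-{2-bromo-4-[(3-methylbut-2-en-1-yl)oxy]phenyl}-1-[2,2-dimethyl-5-(3-methylbut-2-en-1-yl)-8-(triisopropylsilyloxy)-2H-chromen-6-yl]propan-1-ol | O[C@H](c1cc(O[Si](C(C)C)(C(C)C)C(C)C)c2OC(C)(C)C=Cc2c1CC=C(C)C)CCc1ccc(OCC=C(C)C)cc1Br
F5 | step 12 | 2-bromo-4-hydroxy-5-(2-methylbut-3-en-2-yl)benzaldehyde | O=Cc1cc(C(C)(C)C=C)c(O)cc1Br
F6 | step 12 | 2-bromo-4-[(tert-butyldimethylsilyl)oxy]-5-(2-methylbut-3-en-2-yl)benzaldehyde | O=Cc1cc(C(C)(C)C=C)c(O[Si](C)(C)C(C)(C)C)cc1Br
F7 | step 12 | {2-bromo-4-[(tert-butyldimethylsilyl)oxy]-5-(2-methylbut-3-en-2-yl)phenyl}methanol | OCc1cc(C(C)(C)C=C)c(O[Si](C)(C)C(C)(C)C)cc1Br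
F8 | step 12 | [5-bromo-4-(chloromethyl)-2-(2-methylbut-3-en-2-yl)phenoxy](tert-butyl)dimethylsilane | ClCc1cc(C(C)(C)C=C)c(O[Si](C)(C)C(C)(C)C)cc1Br
F9 | step 12 | {2-bromo-4-[(tert-butyldimethylsilyl)oxy]-5-(2-methylbut-3-en-2-yl)benzyl}magnesium chloride | Cl[Mg]Cc1cc(C(C)(C)C=C)c(O[Si](C)(C)C(C)(C)C)cc1Br
F10 | step 12 | chloromagnesium (S)-3-{2-bromo-4-[(tert-butyldimethylsilyl)oxy]-5-(2-methylbut-3-en-2-yl)phenyl}-1-[2,2-dimethyl-5-(3-methylbut-2-en-1-yl)-8-(triisopropylsilyloxy)-2H-chromen-6-yl]propan-1-olate | Cl[Mg]O[C@H](c1cc(O[Si](C(C)C)(C(C)C)C(C)C)c2OC(C)(C)C=Cc2c1CC=C(C)C)CCc1cc(C(C)(C)C=C)c(O[Si](C)(C)C(C)(C)C)cc1Br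
F11 | step 12 | (S)-tert-butyl{[2-(2,2-dimethyl-5-(3-methylbut-2-en-1-yl)-8-(triisopropylsilyloxy)-2H-chromen-6-yl)-6-(2-methylbut-3-en-2-yl)chroman-7-yl]oxy}dimethylsilane | C=CC(C)(C)c1cc2c(cc1O[Si](C)(C)C(C)(C)C)O[C@H](c1cc(O[Si](C(C)C)(C(C)C)C(C)C)c3OC(C)(C)C=Cc3c1CC=C(C)C)CC2
F12 | step 7 | rac-2-chloro-1-[2,2-dimethyl-5-(3-methylbut-2-en-1-yl)-8-(triisopropylsilyloxy)-2H-chromen-6-yl]ethan-1-ol | OC(CCl)c1cc(O[Si](C(C)C)(C(C)C)C(C)C)c2OC(C)(C)C=Cc2c1CC=C(C)C
F13 | step 7 | 2-chloro-1-[2,2-dimethyl-5-(3-methylbut-2-en-1-yl)-8-(triisopropylsilyloxy)-2H-chromen-6-yl]ethan-1-one | O=C(CCl)c1cc(O[Si](C(C)C)(C(C)C)C(C)C)c2OC(C)(C)C=Cc2c1CC=C(C)C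
F14 | step 7 | (R)-2-chloro-1-[2,2-dimethyl-5-(3-methylbut-2-en-1-yl)-8-(triisopropylsilyloxy)-2H-chromen-6-yl]ethan-1-ol | ClC[C@H](O)c1cc(O[Si](C(C)C)(C(C)C)C(C)C)c2OC(C)(C)C=Cc2c1CC=C(C)C
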